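**The vessel.** A closed, stirred vessel holds starting material and free catalyst, and we want to know what stands in it at the asked time.

| flask | starting material | free catalyst | remark | time |
|---|---|---|---|---|
| Saturday's | 20 mM | 0.14 mM | run made earlier |  |
| Sunday's | 20 mM | 0.21 mM | run made earlier |  |
| flask | 20 mM | 0.28 mM |  | 12 min |

- Saturday's (time / min: product / %): 1.00: 7.0; 2.00: 12.7; 5.00: 26.8; 12.0: 52.6
- Sunday's (time / min: product / %): 3.00: 25.9; 6.00: 43.2; 10.0: 61.0; 12.0: 67.0

(standard deviation of a reading: 0.3 percentage points)

1. why nothing more happens at 12 min, or that something still does (forward and back rates have come level / all of the starting material has reacted / no working catalyst is left / it is still moving)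
2. how much product there is at 12 min, in percent of the starting material charged

- the numbers in the tables scatter by 0.3 percentage points (one standard deviation)
- the reaction counts as stopped when no species that holds the starting material changes by six tenths of a point or more over the second half of the time

**One constant.** Suppose the rate of forming product is a constant times the catalyst charged times the share not yet product, which is pseudo-first-order at fixed catalyst. Integrating gives a share not yet product of exp(−constant × dose), where the dose is catalyst charged times time. Sunday's last reading gives 440 M⁻¹ min⁻¹, and we carry this dose constant: the logarithm of one over the share not yet product, divided by the dose. Saturday's last reading gives 444 M⁻¹ min⁻¹, close to Sunday's, so we take the rate as proportional to catalyst.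

**Two extremes.** If the flask kept the pace of Saturday's first minute, 518 M⁻¹ min⁻¹, it would reach 82.5%. If it ran throughout at Sunday's later pace, 431 M⁻¹ min⁻¹, it would reach 76.5%. The readings start fast and then slow, so we place the flask between these two as an estimate. Sunday's constant sits nearer the slow end.

**Our reckoning.** The flask's dose is 0.202 M·s, so we expect 77.3% product. Between 6.00 min and 12 min the same rule adds 25 percentage points, so the flask is still moving.

**The forecast.** It said 77% and it is still moving, reasoning that “The runs roughly overlay on catalyst × time”.

**The result.** The flask gives 77.6% and it is still moving.

    starting material + free catalyst → catalyst intermediate (k = 658 M⁻¹ min⁻¹)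
    catalyst intermediate → free catalyst + product (k = 59.7 min⁻¹)
    starting material ⇌ dormant form (K = 0.340, k = 0.226 min⁻¹)

At 12.0 min the flask still holds 15.7% starting material and 6.58% dormant form. Its own dose constant comes to 444 M⁻¹ min⁻¹. Sunday's constant, applied to the neighbour flask charged with 0.11 mM of free catalyst, gives 44.1%, and that neighbour holds 44.2% product.

All runs are calculated on assumed constants, and the scatter is random.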